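**Retrosynthetic overview**

- Feature: ring A is a phloroglucinol (C4a–C5–C6–C7–C8–C8a) fused to pyranone ring C. C5–C6–C7–C8, with both hydroxyls and the C8 geranyl chain, map onto a γ-geranylated acetoacetate; C4a=C8a map onto the enone of a chiral 2-aryl-2,3-dihydro-4H-pyran-4-one.
- Key disconnection: C8–C8a and C4a–C5, made by [4+2] addition of a 4-geranyl-1-methoxy-1,3-bis(silyloxy)diene to the C5=C6 bond of the (S)-pyranone. C5 carries a phenylsulfinyl group rather than a halogen, because it activates the vinylogous ester and can leave by syn-elimination with the cis 8a-H that the cycloaddition creates.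
- Order of rings: ring C first (asymmetric hetero-Diels–Alder sets C2), then C5 sulfenylation and oxidation; ring A last, by cycloaddition and aromatisation (loss of PhSOH and MeOSiMe3).
- Diene from methyl acetoacetate dianion and geranyl bromide, then two O-silylations; the end is a buffered fluoride desilylation of the 4'-oxygen.

Key step: step 8

Assumption: the (S)-BINOL–titanium catalyst is taken to direct the diene to the Si face of the aryl aldehyde, as this catalyst family does with benzaldehyde; if the sense proves opposite on this substrate, (R)-BINOL is used and nothing else changes.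

**Route**

Step 1
Reactants: 1 4-hydroxybenzaldehyde
Product: 2 4-(tert-butyldimethylsilyloxy)benzaldehyde
Conditions: TBSCl, imidazole, DMF, rt
Reagents that add atoms: tert-butyldimethylsilyl chloride, CC(C)(C)[Si](C)(C)Cl
Why: Imidazole-mediated silylation of the phenol (standard silyl ether formation) masks the acidic OH, which would otherwise quench the titanium catalyst and the silyl dienes used later.

Step 2
Reactants: 2 4-(tert-butyldimethylsilyloxy)benzaldehyde; 3 trans-1-methoxy-3-(trimethylsilyloxy)buta-1,3-diene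
Product: 5 (S)-2-[4-(tert-butyldimethylsilyloxy)phenyl]-2,3-dihydro-4H-pyran-4-one, via open-chain Mukaiyama aldol adduct 4 (not isolated)
Conditions: (S)-BINOL/Ti(OiPr)4 (cat.), 4 Å MS, Et2O, −20 °C; then TFA, CH2Cl2, 0 °C
Reagents that add atoms: none
Why: The BINOL–titanium complex promotes an enantioselective Mukaiyama aldol addition of the silyl dienol ether to the aldehyde (Keck-type stepwise hetero-Diels–Alder reaction), the ligand shielding one carbonyl face so that C–C bond formation on the Si face sets (S) at the future C2, and TFA then closes the adduct to the dihydropyranone with loss of methanol.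

Step 3
Reactants: 5 (S)-2-[4-(tert-butyldimethylsilyloxy)phenyl]-2,3-dihydro-4H-pyran-4-one
Product: 7 (S)-2-[4-(tert-butyldimethylsilyloxy)phenyl]-5-(phenylthio)-2,3-dihydro-4H-pyran-4-one, via 6-chloro-5-(phenylthio)tetrahydropyranone 6 (not isolated)
Conditions: PhSCl (1.05 equiv), CH2Cl2, −78 °C; then Et3N, −78 → 0 °C
Reagents that add atoms: benzenesulfenyl chloride, ClSc1ccccc1
Why: The C5=C6 bond of the vinylogous ester is a nucleophilic enol ether, so the sulfenyl chloride adds with sulfur at C5 and chloride at C6, and Et3N then eliminates HCl through the acidic α-keto C5–H (electrophilic α-sulfenylation of an enone by addition–elimination) without touching C2.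

Step 4
Reactants: 7 (S)-2-[4-(tert-butyldimethylsilyloxy)phenyl]-5-(phenylthio)-2,3-dihydro-4H-pyran-4-one
Product: 8 (2S)-2-[4-(tert-butyldimethylsilyloxy)phenyl]-5-(phenylsulfinyl)-2,3-dihydro-4H-pyran-4-one (both epimers at sulfur)
Conditions: mCPBA (1.0 equiv), NaHCO3, CH2Cl2, −78 °C
Reagents that add atoms: 3-chloroperoxybenzoic acid, O=C(OO)c1cccc(Cl)c1
Why: One equivalent of peracid at low temperature oxidises the sulfide far faster than the electron-poor enol ether or the sulfoxide formed (chemoselective sulfide oxidation); the sulfur stereocentre is uncontrolled and need not be controlled, since it is lost in step 8.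

Step 5
Reactants: 9 methyl acetoacetate; 10 geranyl bromide
Product: 11 methyl (6E)-7,11-dimethyl-3-oxododeca-6,10-dienoate
Conditions: NaH, THF, 0 °C; n-BuLi, 0 °C; then 10, 0 °C → rt
Reagents that add atoms: none
Why: The dianion of methyl acetoacetate alkylates at its more basic terminal γ-carbon (Weiler dianion alkylation), and the primary allylic bromide reacts by SN2 with the E-alkene retained.

Step 6
Reactants: 11 methyl (6E)-7,11-dimethyl-3-oxododeca-6,10-dienoate
Product: 12 methyl (6E)-7,11-dimethyl-3-(trimethylsilyloxy)dodeca-2,6,10-trienoate (2E/2Z mixture)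
Conditions: TMSCl, Et3N, PhMe, rt
Reagents that add atoms: chlorotrimethylsilane, C[Si](C)(C)Cl
Why: The β-keto ester enolises readily and is O-silylated by TMSCl/Et3N (silyl enol ether formation), which gives the first half of the diene.

Step 7
Reactants: 12 methyl (6E)-7,11-dimethyl-3-(trimethylsilyloxy)dodeca-2,6,10-trienoate
Product: 13 (1Z,3Z,6E)-1-methoxy-7,11-dimethyl-1,3-bis(trimethylsilyloxy)dodeca-1,3,6,10-tetraene
Conditions: LDA, THF, −78 °C; TMSCl, −78 °C → rt; used crude
Reagents that add atoms: chlorotrimethylsilane, C[Si](C)(C)Cl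
Why: LDA removes a γ-proton of the silyloxy enoate and the ester dienolate is O-silylated (Chan-type bis-silyl dienol ether synthesis), with the chain expected anti to the diene backbone; the geometry of both enol ether bonds is immaterial to the product because all four carbons become aromatic.

Step 8
Reactants: 8 (2S)-2-[4-(tert-butyldimethylsilyloxy)phenyl]-5-(phenylsulfinyl)-2,3-dihydro-4H-pyran-4-one; 13 (1Z,3Z,6E)-1-methoxy-7,11-dimethyl-1,3-bis(trimethylsilyloxy)dodeca-1,3,6,10-tetraene
Product: 17 (2S)-8-geranyl-5,7-dihydroxy-4'-(tert-butyldimethylsilyloxy)flavanone, via cis-fused sulfinyl cycloadduct 14 (not isolated), via 5,8-dihydro ketal 15 (not isolated), via 7-O-trimethylsilyl flavanone 16 (not isolated)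
Conditions: 13 (3 equiv), PhMe, 60 → 90 °C, sealed tube, Ar; then 1 M aq. citric acid, THF, 0 °C
Reagents that add atoms: none
Why: Proposed new method: the electron-rich diene 13 and the doubly activated C5=C6 bond of 8 should combine in a normal-demand, strongly asynchronous [4+2] addition (in the limit a Mukaiyama–Michael addition followed by collapse of the sulfinyl-stabilised enolate onto the ketene-acetal-derived oxocarbenium carbon), in which the geranyl-bearing diene terminus C4 bonds to C6 of 8 (future C8a) and the ketene-acetal carbon C1 bonds to C5 (future C4a). The closest known reactions are Diels–Alder benzannulations of 1-alkoxy-1,3-bis(silyloxy)dienes with haloquinones and acetylenic esters, and the cycloaddition–sulfoxide elimination sequences of 2-sulfinyl enones, sulfinylquinones and 3-acyl- or 3-sulfinylchromones with siloxydienes; a 2,3-dihydro-4H-pyran-4-one has not been used in this way. Ring A is closed as a six-membered carbocycle by the intermolecular cycloaddition itself (two C–C bonds, suprafacial on both partners), which places the sulfinyl group at C4a cis to 8a-H in 14; this is the geometry a thermal syn-elimination of benzenesulfenic acid needs, whereas a halide at C4a would have only this cis, non-acidic hydrogen to leave with. The 5,8-dihydro ketal 15 then expels methoxytrimethylsilane from C5 and tautomerises through 8-H to the arene 16, and mild aqueous acid frees the 7-hydroxyl while the aryl TBS ether stays. No new stereocentre survives (C4a, C8, C8a and sulfur all become sp2 or are lost), and C2 should be untouched because the medium is neutral and free of Lewis acid and base. The selectivity needed is regiochemical (chain at C8, not C6) and is secured by matched polarisation: the most nucleophilic diene carbon is the one carrying the chain, and C6 of 8 is β to both the ketone and the sulfoxide; the trisubstituted geranyl alkenes are not dienophiles.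

Step 9
Reactants: 17 (2S)-8-geranyl-5,7-dihydroxy-4'-(tert-butyldimethylsilyloxy)flavanone
Product: 18 sophoraflavanone A, (2S)-8-geranyl-5,7,4'-trihydroxyflavanone
Conditions: HF·pyridine, excess pyridine, THF, 0 °C → rt
Reagents that add atoms: none
Why: Fluoride cleaves the aryl silyl ether (desilylation driven by the Si–F bond), and the pyridine buffer keeps the medium neither acidic enough to cyclise the 7-hydroxy/geranyl pair nor basic enough to open the flavanone to the chalcone, so C2 is retained.

**Compound list**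

1 | 4-hydroxybenzaldehyde | O=Cc1ccc(O)cc1 | starting material
2 | 4-(tert-butyldimethylsilyloxy)benzaldehyde | O=Cc1ccc(O[Si](C)(C)C(C)(C)C)cc1 | intermediate
3 | trans-1-methoxy-3-(trimethylsilyloxy)buta-1,3-diene | CO/C=C/C(=C)O[Si](C)(C)C | starting material
4 | (1E,5S)-5-[4-(tert-butyldimethylsilyloxy)phenyl]-1-methoxy-5-(trimethylsilyloxy)pent-1-en-3-one | CO/C=C/C(=O)C[C@@H](c1ccc(O[Si](C)(C)C(C)(C)C)cc1)O[Si](C)(C)C | intermediate
5 | (S)-2-[4-(tert-butyldimethylsilyloxy)phenyl]-2,3-dihydro-4H-pyran-4-one | O=C1C[C@@H](c2ccc(O[Si](C)(C)C(C)(C)C)cc2)OC=C1 | intermediate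
6 | (2S)-2-[4-(tert-butyldimethylsilyloxy)phenyl]-6-chloro-5-(phenylthio)tetrahydro-4H-pyran-4-one (C5/C6 diastereomers) | O=C1C[C@@H](c2ccc(O[Si](C)(C)C(C)(C)C)cc2)OC(Cl)C1Sc1ccccc1 | intermediate
7 | (S)-2-[4-(tert-butyldimethylsilyloxy)phenyl]-5-(phenylthio)-2,3-dihydro-4H-pyran-4-one | O=C1C[C@@H](c2ccc(O[Si](C)(C)C(C)(C)C)cc2)OC=C1Sc1ccccc1 | intermediate
8 | (2S)-2-[4-(tert-butyldimethylsilyloxy)phenyl]-5-(phenylsulfinyl)-2,3-dihydro-4H-pyran-4-one (both epimers at sulfur) | O=C1C[C@@H](c2ccc(O[Si](C)(C)C(C)(C)C)cc2)OC=C1S(=O)c1ccccc1 | intermediate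
9 | methyl acetoacetate | COC(=O)CC(C)=O | starting material
10 | geranyl bromide | CC(C)=CCC/C(C)=C/CBr | starting material
11 | methyl (6E)-7,11-dimethyl-3-oxododeca-6,10-dienoate | COC(=O)CC(=O)CC/C=C(\C)CCC=C(C)C | intermediate
12 | methyl (6E)-7,11-dimethyl-3-(trimethylsilyloxy)dodeca-2,6,10-trienoate (2E/2Z mixture) | COC(=O)C=C(O[Si](C)(C)C)CC/C=C(\C)CCC=C(C)C | intermediate
13 | (1Z,3Z,6E)-1-methoxy-7,11-dimethyl-1,3-bis(trimethylsilyloxy)dodeca-1,3,6,10-tetraene | CO/C(O[Si](C)(C)C)=C/C(O[Si](C)(C)C)=C/C/C=C(\C)CCC=C(C)C | intermediate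
14 | (2S)-2-[4-(tert-butyldimethylsilyloxy)phenyl]-8-geranyl-5-methoxy-4a-(phenylsulfinyl)-5,7-bis(trimethylsilyloxy)-2,3,4a,5,8,8a-hexahydro-4H-chromen-4-one (4a,8a-cis; mixture at C5, C8, S and ring-fusion face) | CC(C)=CCC/C(C)=C/CC1C(O[Si](C)(C)C)=CC(OC)(O[Si](C)(C)C)C2(S(=O)c3ccccc3)C(=O)C[C@@H](c3ccc(O[Si](C)(C)C(C)(C)C)cc3)OC12 | intermediate
15 | (2S)-2-[4-(tert-butyldimethylsilyloxy)phenyl]-8-geranyl-5-methoxy-5,7-bis(trimethylsilyloxy)-2,3,5,8-tetrahydro-4H-chromen-4-one (mixture at C5, C8) | CC(C)=CCC/C(C)=C/CC1C(O[Si](C)(C)C)=CC(OC)(O[Si](C)(C)C)C2=C1O[C@H](c1ccc(O[Si](C)(C)C(C)(C)C)cc1)CC2=O | intermediate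
16 | (2S)-8-geranyl-5-hydroxy-7-(trimethylsilyloxy)-4'-(tert-butyldimethylsilyloxy)flavanone | CC(C)=CCC/C(C)=C/Cc1c(O[Si](C)(C)C)cc(O)c2c1O[C@H](c1ccc(O[Si](C)(C)C(C)(C)C)cc1)CC2=O | intermediate
17 | (2S)-8-geranyl-5,7-dihydroxy-4'-(tert-butyldimethylsilyloxy)flavanone | CC(C)=CCC/C(C)=C/Cc1c(O)cc(O)c2c1O[C@H](c1ccc(O[Si](C)(C)C(C)(C)C)cc1)CC2=O | intermediate
18 | sophoraflavanone A, (2S)-8-geranyl-5,7,4'-trihydroxyflavanone | CC(C)=CCC/C(C)=C/Cc1c(O)cc(O)c2c1O[C@H](c1ccc(O)cc1)CC2=O | target

**Step count and risks**

Total steps: 9. Longest linear sequence: 6 (steps 1, 2, 3, 4, 8, 9); the diene branch (steps 5–7) joins at step 8.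

Steps most likely to fail:

1. Step 8 (Proposed new method).
 - What may go wrong: the cycloaddition may not take place at the hindered, donor-substituted C5=C6 bond, or may stop at the open Mukaiyama–Michael adduct. The diene may be consumed by silyl transfer to the sulfoxide oxygen. Loss of trimethylsilanol instead of methoxytrimethylsilane at C5 would give the 5-O-methyl ether. High pressure or a mild Lewis acid are adjustments of conditions only.
 - Fallback (known chemistry; ring A bought and ring C closed last), setting out from geranyl bromide 10 and returning at 18: purchased 2,4,6-trihydroxyacetophenone is C-geranylated with 10 (K2CO3, acetone) to 3-geranyl-2,4,6-trihydroxyacetophenone F1. MOMCl/i-Pr2NEt (2 equiv) should protect the 4- and 6-hydroxyls and leave the hindered, chelated hydroxyl beside the chain, giving 3-geranyl-2-hydroxy-4,6-bis(methoxymethoxy)acetophenone F2. Claisen–Schmidt condensation with purchased 4-(methoxymethoxy)benzaldehyde (KOH, EtOH) gives 3'-geranyl-2'-hydroxy-4',6',4-tris(methoxymethoxy)chalcone F3. NaOAc in hot EtOH closes the single free phenol onto the enone, which fixes the chain at C8, to racemic 8-geranyl-5,7,4'-tris(methoxymethoxy)flavanone F4. HCl in MeOH at room temperature removes the acetals to racemic sophoraflavanone A F5, and preparative HPLC on a chiral stationary phase delivers 18.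

2. Step 2.
 - What may go wrong: slow turnover and incomplete facial discrimination with the electron-rich aldehyde, and partial loss of the aryl silyl ether in the TFA closure.
 - Fallback (the stereocentre is set by ketone hydrogenation instead of C–C bond formation), setting out from 2 and returning at 5: Roskamp homologation of 2 with ethyl diazoacetate and catalytic SnCl2 gives ethyl 3-[4-(tert-butyldimethylsilyloxy)phenyl]-3-oxopropanoate F6. Noyori hydrogenation with a Ru(II)–(R)-BINAP catalyst should give ethyl (S)-3-[4-(tert-butyldimethylsilyloxy)phenyl]-3-hydroxypropanoate F7. MeNH(OMe)·HCl/i-PrMgCl gives (S)-3-[4-(tert-butyldimethylsilyloxy)phenyl]-3-hydroxy-N-methoxy-N-methylpropanamide F8. Ethynylmagnesium bromide gives (S)-5-[4-(tert-butyldimethylsilyloxy)phenyl]-5-hydroxypent-1-yn-3-one F9, which cyclises 6-endo (PdCl2(MeCN)2 or AgOTf) to 5.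

3. Step 3.
 - What may go wrong: attack of the sulfenyl chloride on the silyloxyarene ring, double sulfenylation, or base-induced opening of the pyranone ring during dehydrochlorination with erosion at C2.
 - Fallback (sulfur introduced by cross-coupling instead of electrophilic substitution), setting out from 5 and returning at 7: NBS in CH2Cl2 at 0 °C brominates C5 to (S)-5-bromo-2-[4-(tert-butyldimethylsilyloxy)phenyl]-2,3-dihydro-4H-pyran-4-one F10. Pd2(dba)3/Xantphos-catalysed C–S coupling with thiophenol and i-Pr2NEt in dioxane at 80 °C gives 7.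

**Further compounds**

F1 | step 8 | 3-geranyl-2,4,6-trihydroxyacetophenone | CC(=O)c1c(O)cc(O)c(C/C=C(\C)CCC=C(C)C)c1O
F2 | step 8 | 3-geranyl-2-hydroxy-4,6-bis(methoxymethoxy)acetophenone | CC(=O)c1c(OCOC)cc(OCOC)c(C/C=C(\C)CCC=C(C)C)c1O
F3 | step 8 | 3'-geranyl-2'-hydroxy-4',6',4-tris(methoxymethoxy)chalcone | COCOc1ccc(/C=C/C(=O)c2c(OCOC)cc(OCOC)c(C/C=C(\C)CCC=C(C)C)c2O)cc1
F4 | step 8 | racemic 8-geranyl-5,7,4'-tris(methoxymethoxy)flavanone | COCOc1ccc(C2CC(=O)c3c(OCOC)cc(OCOC)c(C/C=C(\C)CCC=C(C)C)c3O2)cc1
F5 | step 8 | racemic sophoraflavanone A | CC(C)=CCC/C(C)=C/Cc1c(O)cc(O)c2c1OC(c1ccc(O)cc1)CC2=O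
F6 | step 2 | ethyl 3-[4-(tert-butyldimethylsilyloxy)phenyl]-3-oxopropanoate | CCOC(=O)CC(=O)c1ccc(O[Si](C)(C)C(C)(C)C)cc1
F7 | step 2 | ethyl (S)-3-[4-(tert-butyldimethylsilyloxy)phenyl]-3-hydroxypropanoate | CCOC(=O)C[C@@H](c1ccc(O[Si](C)(C)C(C)(C)C)cc1)O
F8 | step 2 | (S)-3-[4-(tert-butyldimethylsilyloxy)phenyl]-3-hydroxy-N-methoxy-N-methylpropanamide | CON(C)C(=O)C[C@@H](c1ccc(O[Si](C)(C)C(C)(C)C)cc1)O
F9 | step 2 | (S)-5-[4-(tert-butyldimethylsilyloxy)phenyl]-5-hydroxypent-1-yn-3-one | C#CC(=O)C[C@@H](c1ccc(O[Si](C)(C)C(C)(C)C)cc1)O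
F10 | step 3 | (S)-5-bromo-2-[4-(tert-butyldimethylsilyloxy)phenyl]-2,3-dihydro-4H-pyran-4-one | O=C1C[C@@H](c2ccc(O[Si](C)(C)C(C)(C)C)cc2)OC=C1Br
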